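Everything rests on cutting the single bond between the 4-hydroxy-3-methoxyphenyl ring and the exocyclic vinylic carbon C7, the only atom linking that ring to the γ-butyrolactone (ring atoms O1, C2, C3, C4, C5; C7 is doubly bonded to C3). A Heck–Matsuda arylation forms this bond and, in the same operation, installs the E-configured C3=C7 alkene, with the phenol left free and the C4 stereocentre untouched. Its substrate is the (R)-α-methylene lactone already bearing the 3,4-dimethoxybenzyl group on C4, whose configuration comes from a rhodium-catalysed asymmetric hydrogenation of a Stobbe half-ester; the partner is the diazonium tetrafluoroborate of 4-amino-2-methoxyphenol.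

Key step: step 7

Assumption: the (S,S) antipode of Et-DuPhos (1,2-bis[(2S,5S)-2,5-diethylphospholan-1-yl]benzene) is taken to give the R acid, by analogy with carboxylate-directed rhodium hydrogenations of itaconate-type half-esters; the optical rotation of the derived β-benzyl lactone is the checkpoint, and the (R,R) ligand would be used if the sense proved opposite.

Step 1
Reactants: 1 veratraldehyde (3,4-dimethoxybenzaldehyde); 2 dimethyl succinate
Product: 4 (E)-4-(3,4-dimethoxyphenyl)-3-(methoxycarbonyl)but-3-enoic acid, via paraconic ester 3 (not isolated)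
Conditions: NaOMe (1.5 equiv), MeOH, reflux; then aq. HCl
Reagents that add atoms: none
Why: Stobbe condensation, in which the succinate enolate adds to the aldehyde, the aldolate closes onto the distal ester to give lactone 3, and methoxide-induced E1cB ring opening should deliver the conjugated E half-ester as its unreactive carboxylate.

Step 2
Reactants: 4 (E)-4-(3,4-dimethoxyphenyl)-3-(methoxycarbonyl)but-3-enoic acid
Product: 5 (R)-4-(3,4-dimethoxyphenyl)-3-(methoxycarbonyl)butanoic acid
Conditions: H2 (5 bar), [Rh(cod)((S,S)-Et-DuPhos)]OTf (0.5 mol%), NaOMe (10 mol%), MeOH, 25 °C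
Reagents that add atoms: none
Why: Rhodium–bisphospholane asymmetric hydrogenation of a β-aryl itaconate half-ester, in which the alkene and the CH2CO2 arm chelate the metal and the C2-symmetric (S,S) ligand should direct H2 to the face that makes the new stereocentre R.

Step 3
Reactants: 5 (R)-4-(3,4-dimethoxyphenyl)-3-(methoxycarbonyl)butanoic acid
Product: 7 (R)-4-(3,4-dimethoxybenzyl)dihydrofuran-2(3H)-one, via hydroxy acid 6 (not isolated)
Conditions: KOH (1 equiv), EtOH, 0 °C; CaCl2, NaBH4, −10 °C to rt; then aq. HCl, rt
Reagents that add atoms: none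
Why: Chemoselective borohydride reduction, in which Ca(BH4)2 formed in the flask reduces the methyl ester but not the potassium carboxylate, and acidification lactonises γ-hydroxy acid 6; the stereocentre is not involved and becomes C4 (R).

Step 4
Reactants: 7 (R)-4-(3,4-dimethoxybenzyl)dihydrofuran-2(3H)-one
Product: 8 (3S,4R)-3-[(dimethylamino)methyl]-4-(3,4-dimethoxybenzyl)dihydrofuran-2(3H)-one
Conditions: LiN(i-Pr)2, THF, −78 °C; then CH2=NMe2+ I−, −78 °C to rt
Reagents that add atoms: N,N-dimethylmethyleneiminium iodide (Eschenmoser's salt), C=[N+](C)C.[I-]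
Why: Mannich aminomethylation of the lactone lithium enolate, which can form only at C3, with the iminium ion expected to enter trans to the C4 benzyl group (this C3 centre is erased in step 5).

Step 5
Reactants: 8 (3S,4R)-3-[(dimethylamino)methyl]-4-(3,4-dimethoxybenzyl)dihydrofuran-2(3H)-one
Product: 10 (R)-4-(3,4-dimethoxybenzyl)-3-methylenedihydrofuran-2(3H)-one, via ammonium iodide 9 (not isolated)
Conditions: MeI, MeOH, rt; then aq. NaHCO3, CH2Cl2, rt
Reagents that add atoms: none
Why: Exhaustive N-methylation followed by a Hofmann-type E1cB elimination of trimethylamine should give the exocyclic alkene, and hydrogencarbonate is too weak a base to move the double bond into the ring, so C4 stays R.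

Step 6
Reactants: 11 4-amino-2-methoxyphenol
Product: 12 4-hydroxy-3-methoxybenzenediazonium tetrafluoroborate
Conditions: HBF4 (48% aq., 2.2 equiv), EtOH, 0 °C; t-BuONO (1.2 equiv); then Et2O, −20 °C
Reagents that add atoms: tert-butyl nitrite, CC(C)(C)ON=O; tetrafluoroboric acid, [H+].F[B-](F)(F)F
Why: Diazotisation of an arylamine with an alkyl nitrite in strong acid, where the excess acid and the non-nucleophilic counter-ion should keep the phenol protonated, suppressing azo coupling and quinone diazide formation, and the salt precipitates on adding ether.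

Step 7
Reactants: 10 (R)-4-(3,4-dimethoxybenzyl)-3-methylenedihydrofuran-2(3H)-one; 12 4-hydroxy-3-methoxybenzenediazonium tetrafluoroborate (1.2 equiv)
Product: 13 (R,E)-4-(3,4-dimethoxybenzyl)-3-(4-hydroxy-3-methoxybenzylidene)dihydrofuran-2(3H)-one
Conditions: Pd(OAc)2 (5 mol%), MeCN, 25 °C, no base
Reagents that add atoms: none
Why: Pd(OAc)2 is reduced in the flask to zerovalent palladium, which takes up the diazonium ion of 12 with loss of N2 to give a cationic arylpalladium species; syn insertion of the exocyclic C3=C7 alkene of 10 places the aryl group on the unsubstituted terminus C7 and palladium on C3, and rotation about C3–C7 followed by syn β-hydride elimination of a C7 hydrogen releases 13 and HBF4. The closest known reaction type is the Heck–Matsuda arylation of α-methylene-γ-butyrolactones with arenediazonium tetrafluoroborates, phenol-derived ones included. No ring is closed and no stereocentre is made; C4 is a spectator and should keep its R configuration because the medium is base-free and acidic, so the C4 hydrogen is never removed as a proton. The regiochemistry of insertion follows from the 1,1-disubstituted acrylate-type alkene, whose only accessible and electronically preferred site for the aryl group is C7. The step needs elimination toward C7 and not toward C4: the benzylic C7 hydrogens rotate freely into a syn-coplanar position and give an aryl-conjugated trisubstituted alkene, whereas the single C4 hydrogen is held by the five-membered ring at a poor dihedral angle to palladium and would give a tetrasubstituted alkene. The E geometry is expected because the elimination rotamer turns the aryl group away from the lactone carbonyl, as in acrylate arylations, and the free phenol is tolerated since no base is present to form a phenoxide or quinone diazide; chromatography removes any endocyclic isomer.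

Compound list
1 | veratraldehyde (3,4-dimethoxybenzaldehyde) | COc1ccc(C=O)cc1OC | starting material
2 | dimethyl succinate | COC(=O)CCC(=O)OC | starting material
3 | methyl 2-(3,4-dimethoxyphenyl)-5-oxotetrahydrofuran-3-carboxylate (paraconic ester; racemic mixture of diastereomers, stereocentres undefined) | COC(=O)C1CC(=O)OC1c1ccc(OC)c(OC)c1 | intermediate
4 | (E)-4-(3,4-dimethoxyphenyl)-3-(methoxycarbonyl)but-3-enoic acid | COC(=O)/C(CC(=O)O)=C/c1ccc(OC)c(OC)c1 | intermediate
5 | (R)-4-(3,4-dimethoxyphenyl)-3-(methoxycarbonyl)butanoic acid | COC(=O)[C@H](Cc1ccc(OC)c(OC)c1)CC(=O)O | intermediate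
6 | (R)-3-(3,4-dimethoxybenzyl)-4-hydroxybutanoic acid | OC[C@H](Cc1ccc(OC)c(OC)c1)CC(=O)O | intermediate
7 | (R)-4-(3,4-dimethoxybenzyl)dihydrofuran-2(3H)-one | O=C1C[C@@H](Cc2ccc(OC)c(OC)c2)CO1 | intermediate
8 | (3S,4R)-3-[(dimethylamino)methyl]-4-(3,4-dimethoxybenzyl)dihydrofuran-2(3H)-one | CN(C)C[C@H]1C(=O)OC[C@@H]1Cc1ccc(OC)c(OC)c1 | intermediate
9 | {[(3S,4R)-4-(3,4-dimethoxybenzyl)-2-oxotetrahydrofuran-3-yl]methyl}trimethylammonium iodide | C[N+](C)(C)C[C@H]1C(=O)OC[C@@H]1Cc1ccc(OC)c(OC)c1.[I-] | intermediate
10 | (R)-4-(3,4-dimethoxybenzyl)-3-methylenedihydrofuran-2(3H)-one | C=C1C(=O)OC[C@@H]1Cc1ccc(OC)c(OC)c1 | intermediate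
11 | 4-amino-2-methoxyphenol | COc1cc(N)ccc1O | starting material
12 | 4-hydroxy-3-methoxybenzenediazonium tetrafluoroborate | COc1cc([N+]#N)ccc1O.F[B-](F)(F)F | intermediate
13 | (R,E)-4-(3,4-dimethoxybenzyl)-3-(4-hydroxy-3-methoxybenzylidene)dihydrofuran-2(3H)-one | COc1cc(/C=C2/C(=O)OC[C@@H]2Cc2ccc(OC)c(OC)c2)ccc1O | target

Total step count: 7. Longest linear sequence: 6 steps (steps 1, 2, 3, 4, 5 and 7); step 6 is a one-step branch. No step follows the key step.

Steps most likely to fail

1. Step 7. After insertion, palladium on C3 may eliminate the C4 hydrogen instead of a C7 hydrogen, or the palladium hydride may re-add and walk the double bond into the ring; both processes flatten C4 and lead to an achiral butenolide. Insertion on the face away from the C4 benzyl group leaves palladium cis to that hydrogen, so this pathway is geometrically open. The fallback replaces the arylation by an aldol condensation; it sets out from lactone 7 and returns at target 13. Vanillin is silylated (t-BuMe2SiCl, imidazole, DMF) to 4-(tert-butyldimethylsilyloxy)-3-methoxybenzaldehyde F1. The lithium enolate of 7 (LiN(i-Pr)2, THF, −78 °C) adds to it to give the β-hydroxy lactone F2 (trans at C3/C4, both carbinol epimers). MsCl and Et3N in CH2Cl2 at 0 °C give the mesylate F3, from which DBU eliminates methanesulfonate by an E1cB path to the E-benzylidene lactone silyl ether F4. n-Bu4NF buffered with AcOH in THF at 0 °C then removes the silyl group to give 13.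

2. Step 6. The electron-rich aminophenol may be oxidised by the nitrosating agent, the diazonium ion may couple with unreacted phenol, or the salt may lose HBF4 to a quinone diazide during isolation. The fallback changes the electrophile class and the catalytic manifold; it sets out from methylene lactone 10 and returns at target 13. Purchased 4-iodo-2-methoxyphenol is coupled with 10 in a ligand-free phase-transfer Mizoroki–Heck reaction (Pd(OAc)2, KOAc, n-Bu4NBr, DMF, 60 °C), a known arylation of α-methylene-γ-butyrolactones in which the weak carboxylate base limits double-bond migration. This fallback makes no new compound (entry F0).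

3. Step 2. Facial discrimination in the hydrogenation may be incomplete, or trace impurities from the Stobbe step may inhibit the cationic rhodium catalyst, leaving 5 in low enantiomeric purity. The fallback uses stoichiometric auxiliary control in place of asymmetric catalysis; it sets out from veratraldehyde 1 and returns at lactone 7. Knoevenagel–Doebner condensation of 1 with malonic acid (pyridine, piperidine, 90 °C) gives (E)-3-(3,4-dimethoxyphenyl)acrylic acid F5, and H2 over Pd/C in EtOAc gives 3-(3,4-dimethoxyphenyl)propanoic acid F6. Activation with t-BuCOCl/Et3N and acylation of (S)-4-benzyloxazolidin-2-one (LiCl, THF) gives (S)-4-benzyl-3-[3-(3,4-dimethoxyphenyl)propanoyl]oxazolidin-2-one F7. Its chelated Z sodium enolate (NaN(SiMe3)2, THF, −78 °C) is alkylated by tert-butyl bromoacetate on the face away from the auxiliary benzyl group, which should give tert-butyl (R)-4-[(S)-4-benzyl-2-oxooxazolidin-3-yl]-3-(3,4-dimethoxybenzyl)-4-oxobutanoate F8. LiBH4 in wet THF at 0 °C reduces the imide carbonyl to the primary alcohol and releases the auxiliary, giving tert-butyl (R)-3-(3,4-dimethoxybenzyl)-4-hydroxybutanoate F9. CF3CO2H in CH2Cl2 removes the tert-butyl group and closes the lactone to 7.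

Further compounds
F1 | step 7 | 4-(tert-butyldimethylsilyloxy)-3-methoxybenzaldehyde | COc1cc(C=O)ccc1O[Si](C)(C)C(C)(C)C
F2 | step 7 | (3S,4R)-3-{[4-(tert-butyldimethylsilyloxy)-3-methoxyphenyl](hydroxy)methyl}-4-(3,4-dimethoxybenzyl)dihydrofuran-2(3H)-one (both carbinol epimers) | COc1cc(C(O)[C@H]2C(=O)OC[C@@H]2Cc2ccc(OC)c(OC)c2)ccc1O[Si](C)(C)C(C)(C)C
F3 | step 7 | [4-(tert-butyldimethylsilyloxy)-3-methoxyphenyl][(3S,4R)-4-(3,4-dimethoxybenzyl)-2-oxotetrahydrofuran-3-yl]methyl methanesulfonate (both epimers) | COc1cc(C(OS(C)(=O)=O)[C@H]2C(=O)OC[C@@H]2Cc2ccc(OC)c(OC)c2)ccc1O[Si](C)(C)C(C)(C)C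
F4 | step 7 | (R,E)-3-[4-(tert-butyldimethylsilyloxy)-3-methoxybenzylidene]-4-(3,4-dimethoxybenzyl)dihydrofuran-2(3H)-one | COc1cc(/C=C2/C(=O)OC[C@@H]2Cc2ccc(OC)c(OC)c2)ccc1O[Si](C)(C)C(C)(C)C
F0 | step 6 | none | none
F5 | step 2 | (E)-3-(3,4-dimethoxyphenyl)acrylic acid | COc1ccc(/C=C/C(=O)O)cc1OC
F6 | step 2 | 3-(3,4-dimethoxyphenyl)propanoic acid | COc1ccc(CCC(=O)O)cc1OC
F7 | step 2 | (S)-4-benzyl-3-[3-(3,4-dimethoxyphenyl)propanoyl]oxazolidin-2-one | COc1ccc(CCC(=O)N2[C@@H](Cc3ccccc3)COC2=O)cc1OC
F8 | step 2 | tert-butyl (R)-4-[(S)-4-benzyl-2-oxooxazolidin-3-yl]-3-(3,4-dimethoxybenzyl)-4-oxobutanoate | COc1ccc(C[C@H](CC(=O)OC(C)(C)C)C(=O)N2[C@@H](Cc3ccccc3)COC2=O)cc1OC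
F9 | step 2 | tert-butyl (R)-3-(3,4-dimethoxybenzyl)-4-hydroxybutanoate | COc1ccc(C[C@H](CC(=O)OC(C)(C)C)CO)cc1OC
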